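## Structural features

Compound 22 is a 5,6,7,8-tetrahydro-1H-isochromen-8-one: a 2H-pyran ring (C1, O2, C3, C4) fused through the C4a=C8a double bond to a cyclohexenone ring, with an (E)-prop-1-enyl chain on C3. The unit O2–C3=C4–C4a=C8a–C8=O is a doubly vinylogous ester extended by the propenyl alkene, so it tolerates mild acid but not hydrogenation, hydride reagents or strong nucleophiles. C7 is a quaternary stereocentre carrying a methyl group and the tertiary ester of 4-hydroxy-2-methoxy-6-methylbenzoic acid, a benzoate with both ortho positions substituted, and it lies between the C8 ketone and the C6 carbinol. C6 and C7 are adjacent, both R, with their oxygens cis, so a free C6 alkoxide can take over the aroyl group or open the C6–C7 bond by retro-aldol cleavage. C5 is a γ position of the enone and C6 carries an oxygen β to it, which makes vinylogous elimination a standing risk in basic steps. The real difficulty is the hindered tertiary aroyloxy group on a quaternary carbon in a fixed relationship to C6, together with building the pyran with C1 at the CH2 level so that nothing near the ketone needs reduction afterwards. The key step uses the fact that O2 joins C1 to C3: C3, its propenyl group and O2 can arrive as a but-2-enoate ester of a C1 alcohol on C8a, and C4 is then a methyl group on C4a whose protons are vinylogous to the C8 ketone and, because C7 has no hydrogen, are among the few acidic ones.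

## Logic of the disconnections

22 ⇒ 21. Only the two O–Si bonds are cut. The phenol and the C6 hydroxyl must be masked through every basic step (acyl shift, retro-aldol, consumption of base). The skeleton is unchanged, and the forward step must be non-basic, which points to acidic fluoride.

21 ⇒ 18. The C3–C4 bond is cut and O2–C3 becomes an ester C–O bond, so the pyran opens to a monocyclic enone. C1 stays CH2 and C3 arrives at the carboxyl level that the enol ether needs, so no redox correction follows. The forward step needs γ-deprotonation at the C4a methyl group, carbonyl attack instead of conjugate addition, and survival of two esters and two silyl ethers. The design of 18 answers these demands as follows: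
- O6 is kept as a silyl ether, because an alkoxide there would migrate the aroyl group or trigger retro-aldol cleavage.
- The phenol is silylated, so it neither consumes base nor meets the oxidant of step 4 unprotected.
- C7 is quaternary, so no α′ proton competes.
- The ester is the conjugated (E)-but-2-enoate, put on without amine-induced deconjugation.
- The base is LiN(SiMe3)2 in excess of two equivalents, strong enough for the enone γ-protons but too weak for the lateral methyl group of the aroyl ester.

18 ⇒ 16 + 17. The ester C–O bond on C1 is cut. This separates the four-carbon acyl unit from the ring, and the forward step is a simple acylation of a primary allylic alcohol that must keep the double bond conjugated and E.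

16 ⇒ 14 + 15. The C8a–C1 bond is cut. C1 comes in as CH2OH by an sp2–sp3 coupling, so no carbonyl group at C1 ever has to be reduced beside the C8 ketone. The forward step must couple a hindered, tetrasubstituted α-iodoenone.

14 ⇒ 13. The C8a–I bond is cut. The forward step must halogenate the enone α-carbon without touching the electron-rich arene.

13 ⇒ 11. The C4a–C4 bond (the methyl group) is cut and the C4a=C8a unsaturation is taken out and put back. The enone is the natural acceptor for a methyl nucleophile, and re-oxidation erases the transient C4a stereocentre. A route through a C8/C4a β-diketone (enone oxidation, chloroformylation, methyl coupling, aldehyde reduction) was weighed and set aside, because the β-silyloxy diketone is prone to elimination and chloroformylation of an unsymmetrical dione has no regiocontrol.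

11 ⇒ 9. The C4a=C8a double bond is removed. The demand is regioselective dehydrogenation, which is trivial here because only C8a carries α-hydrogens.

9 ⇒ 8. The O6–Si bond is cut. Silylation must be fast and non-basic.

8 ⇒ 7. The C6–H bond is cut, which turns the carbinol into a ketone and makes the ring achiral, with a mirror plane through C7 and C4a. Both stereocentres therefore come from one catalytic desymmetrisation. The forward step must choose one of two enantiotopic carbonyls and the face anti to the aroyloxy group, and must stop at mono-reduction.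

7 ⇒ 4 + 5. The C7–O bond is cut. Making this bond by oxidation at carbon, with the oxygen arriving already acylated, avoids acylating a tertiary alcohol with a di-ortho-substituted acid. The forward step needs an electrophilic carboxylate equivalent that the enol of 5 attacks at C2.

4 ⇒ 3 ⇒ 2 ⇒ 1. The acid is taken back to the aldehyde, then the O–CH3 and O–Si bonds are cut. Oxidation of an aldehyde is used because saponification of a 2,6-disubstituted benzoate ester would not spare an aryl silyl ether. The forward steps rely on the hydrogen-bonded 2-OH being the less reactive phenol.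

## Other disconnections considered

Alternative 1: The cut is made in the C1-oxo analogue of 21, at C4a–C8a of the carbocycle and O2–C1 of the heterocycle, leading back to the open-chain ynone β-keto ester A1. In the forward step Cs2CO3 forms the C8a carbanion, which adds 6-exo-dig to the ynone β-carbon C4a, and the C3 oxygen of the resulting allenolate closes on the C1 ester to give the fused 2-pyranone A2.
- In its favour: two rings and two bonds form in one operation under a carbonate base, against one ring and one bond under a lithium amide in 18 → 21. On bond economy of the key step and mildness of the base it is the better plan. It leaves C6 and C7 untouched, which is equal to the chosen plan.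
- Against it: A2 carries C1 as a lactone carbonyl. Converting it to the CH2 of 21 needs a reduction that spares the C8 ketone, the aryl ester and the dienyl ether, and no selective method is at hand.
- Against it: A1 must hold the C6/C7 pair in an open chain, so the tertiary aroyl ester has to be made without the symmetry that 7 offers. Its C5 protons are propargylic and next to the silyloxy-bearing C6, which invites allene formation and elimination under the same base.
- Comparison: the alternative reaches the wrong oxidation level at C1 and the chosen plan the right one. Both rely on a stabilised carbanion; the 6-exo-dig closure is regiochemically unambiguous, whereas the chosen plan depends on γ-site selection. The redox correction and the open-chain stereodiad make the alternative longer overall.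

Alternative 2: The C7–C8 bond is cut, leading to the 2H-pyran A3, which carries the C8 aldehyde on C8a and a side chain on C4a ending in the C7 methyl ketone with the C6 silyl ether. In the forward step a chiral aminoindanol-derived N-pentafluorophenyl triazolium salt with an amine base gives the carbene, which converts the aldehyde into an acyl-anion equivalent that adds to the C7 ketone and closes the carbocycle as the tertiary α-ketol A4.
- In its favour: the step is catalytic and mild, and it creates the quaternary C7 stereocentre in the ring-closing event. The chosen key step creates no stereocentre, so on this point the alternative is better. Six-membered aldehyde–ketone benzoin closures are a known reaction type, which is equal in precedent.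
- Against it: the tertiary hydroxyl of A4 must afterwards be acylated with the hindered acid, the hardest acylation the molecule offers, on an α-ketol that can rearrange.
- Against it: the aldehyde of A3 is a doubly vinylogous formate and a poor electrophile for the carbene, and a monocyclic 2H-pyran is liable to electrocyclic ring opening.
- Against it: the cis relationship of O6 and O7 would rest on the catalyst overriding the substrate.
- Comparison: the chosen plan sets C7 early on a symmetric dione and keeps the aroyl group on it throughout. The alternative's catalytic closure is more elegant than an enolate acylation, but the late esterification makes it less secure and no shorter.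

Alternative 3: The C5–C6 and C8–C8a bonds are cut, leading to the aldehyde ester A5 (C6 aldehyde, quaternary C7, C8 methyl ester) and methyl acetoacetate A6. In the forward step the dianion of A6 adds through its terminal carbon to the aldehyde and its central carbon then closes on the C8 ester in a Dieckmann step, giving the enolised dione ester A7.
- In its favour: it is the most convergent of the four plans and better than the chosen one on that point. The carbocycle and two C–C bonds form from two small pieces, C1 arrives on C8a, and the C4a oxygen is a handle for the methyl group.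
- Against it: A5 is a quaternary, enantiopure aldehyde ester prone to deformylation. The C6 configuration would depend on 1,2-induction from a centre whose three substituents differ little.
- Against it: the aldol alkoxide at C6 sits next to the aroyl ester under strongly basic conditions, and the Dieckmann closure must attack an ester flanked by a quaternary carbon.
- Against it: A7 still needs differentiation of the C4a enol from the C8 ketone, a methyl coupling, and reduction of the C1 ester beside two carbonyl groups.
- Comparison: both plans use classical enolate acylation (equal). The alternative builds the ring faster but leaves more functional-group surgery after its key step than 21 needs.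

Key step: step 12

Remark (configuration check): the 6R,7R descriptors of 22 place O6 and O7 on the same face; 8 to 21 are drawn with that configuration, and the SMILES of 18 and 21 were checked centre by centre against 22.

Remark (assumption): 1, 5, 15, 17, PhI(OAc)2 and the (S)-oxazaborolidine are taken as commercially available. Atom labels C1 to C8a follow the isochromene numbering of 22 for all intermediates. TBS = tert-butyldimethylsilyl and TBSO = its oxy group.

## Route

Step 1
Reactants: 1 2,4-dihydroxy-6-methylbenzaldehyde
Product: 2 4-(TBSO)-2-hydroxy-6-methylbenzaldehyde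
Conditions: TBSCl (1.05 equiv), imidazole, CH2Cl2, 0 °C
Reagents that add atoms: tert-butyldimethylsilyl chloride, CC(C)(C)[Si](C)(C)Cl
Why: Regioselective O-silylation: the 4-OH is the more acidic and accessible phenol, while the 2-OH is held in a hydrogen bond to the aldehyde and should stay free.

Step 2
Reactants: 2 4-(TBSO)-2-hydroxy-6-methylbenzaldehyde
Product: 3 4-(TBSO)-2-methoxy-6-methylbenzaldehyde
Conditions: MeI, Ag2O, MeCN, rt, dark
Reagents that add atoms: iodomethane, CI
Why: Purdie-type O-methylation with Ag2O works under neutral conditions, so the chelated phenol is methylated without the carbonate or hydroxide bases that cleave an aryl silyl ether para to a carbonyl group.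

Step 3
Reactants: 3 4-(TBSO)-2-methoxy-6-methylbenzaldehyde
Product: 4 4-(TBSO)-2-methoxy-6-methylbenzoic acid
Conditions: NaClO2, NaH2PO4, 2-methylbut-2-ene, t-BuOH/H2O, rt
Reagents that add atoms: sodium chlorite, [Na+].[O-]Cl=O
Why: Pinnick oxidation converts the hindered aldehyde into the acid near pH 4, where the aryl silyl ether survives, and the alkene scavenger removes HOCl before it can chlorinate the electron-rich ring.

Step 4
Reactants: 4 4-(TBSO)-2-methoxy-6-methylbenzoic acid (2.1 equiv); 5 2-methylcyclohexane-1,3-dione
Product: 7 1-methyl-2,6-dioxocyclohexyl 4-(TBSO)-2-methoxy-6-methylbenzoate, via bis(aroyloxy)iodobenzene 6 (not isolated)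
Conditions: PhI(OAc)2, PhCl, 45 °C, reduced pressure (AcOH removed); then 5, MeCN, rt
Reagents that add atoms: none
Why: Ligand exchange gives the bis(aroyloxy) derivative of trivalent iodine; the enol of the 2-substituted 1,3-dione binds to iodine and a carboxylate ligand is delivered to C2 with loss of iodobenzene (α-acyloxylation of 1,3-dicarbonyl compounds by iodobenzene dicarboxylates). The tertiary C–O bond is thus made by oxidation at carbon and not by acylation of a tertiary alcohol, and the product is achiral.

Step 5
Reactants: 7 1-methyl-2,6-dioxocyclohexyl 4-(TBSO)-2-methoxy-6-methylbenzoate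
Product: 8 (1R,2R)-2-hydroxy-1-methyl-6-oxocyclohexyl 4-(TBSO)-2-methoxy-6-methylbenzoate
Conditions: (S)-2-methyl-CBS-oxazaborolidine [(S)-tetrahydro-1-methyl-3,3-diphenyl-1H,3H-pyrrolo[1,2-c][1,3,2]oxazaborole] (20 mol%), BH3·SMe2 (0.6 equiv), THF, −40 °C; MeOH
Reagents that add atoms: none
Why: Corey–Bakshi–Shibata desymmetrisation of a 2,2-disubstituted cyclic 1,3-dione: with quaternary C7 as the large group the (S)-catalyst should give the R carbinol, and its preferred enantioface coincides with the methyl face (anti to the axial aroyloxy group) for only one of the two enantiotopic carbonyls, so O6 should end up cis to O7 with C6 and C7 both R. Boron-bound oxygen is not basic enough to start an O7-to-O6 acyl shift, and the hydroxy ketone should be reduced further only slowly.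

Step 6
Reactants: 8 (1R,2R)-2-hydroxy-1-methyl-6-oxocyclohexyl 4-(TBSO)-2-methoxy-6-methylbenzoate
Product: 9 (1R,2R)-2-(TBSO)-1-methyl-6-oxocyclohexyl 4-(TBSO)-2-methoxy-6-methylbenzoate
Conditions: TBSOTf, 2,6-lutidine, CH2Cl2, −78 → 0 °C
Reagents that add atoms: tert-butyldimethylsilyl trifluoromethanesulfonate, CC(C)(C)[Si](C)(C)OS(=O)(=O)C(F)(F)F
Why: A silyl triflate with a hindered pyridine base silylates the hindered secondary alcohol quickly without forming an alkoxide, which closes the window for acyl migration and blocks retro-aldol opening in all later basic steps.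

Step 7
Reactants: 9 (1R,2R)-2-(TBSO)-1-methyl-6-oxocyclohexyl 4-(TBSO)-2-methoxy-6-methylbenzoate
Product: 11 (1R,6R)-6-(TBSO)-1-methyl-2-oxocyclohex-3-en-1-yl 4-(TBSO)-2-methoxy-6-methylbenzoate, via trimethylsilyl enol ether 10 (not isolated)
Conditions: Me3SiOTf, Et3N, CH2Cl2, 0 °C; then Pd(OAc)2, MeCN, rt
Reagents that add atoms: none
Why: Saegusa–Ito dehydrogenation: only C8a carries α-hydrogens, so soft enolisation gives a single silyl enol ether, and divalent palladium then forms the palladium enolate and loses the C4a hydrogen by β-hydride elimination. Soft enolisation keeps strong amide bases away from the laterally acidic aroyl methyl group.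

Step 8
Reactants: 11 (1R,6R)-6-(TBSO)-1-methyl-2-oxocyclohex-3-en-1-yl 4-(TBSO)-2-methoxy-6-methylbenzoate
Product: 13 (1R,6R)-6-(TBSO)-1,4-dimethyl-2-oxocyclohex-3-en-1-yl 4-(TBSO)-2-methoxy-6-methylbenzoate, via trimethylsilyl enol ether 12 (not isolated)
Conditions: Me2CuLi (from MeLi, CuI), Me3SiCl, THF, −78 °C; then Pd(OAc)2, MeCN, rt
Reagents that add atoms: lithium dimethylcuprate, [Li+].C[Cu-]C
Why: Chlorosilane-accelerated Gilman conjugate addition puts the methyl group (the future C4) on C4a and traps the enolate regiospecifically; a second Saegusa–Ito oxidation removes the only β-hydrogen (on C4a) and erases the transient C4a stereocentre. At −78 °C conjugate addition should outrun reductive cleavage of the α′-aroyloxy group, and the hindered benzoate is inert to the cuprate.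

Step 9
Reactants: 13 (1R,6R)-6-(TBSO)-1,4-dimethyl-2-oxocyclohex-3-en-1-yl 4-(TBSO)-2-methoxy-6-methylbenzoate
Product: 14 (1R,6R)-6-(TBSO)-3-iodo-1,4-dimethyl-2-oxocyclohex-3-en-1-yl 4-(TBSO)-2-methoxy-6-methylbenzoate
Conditions: I2, pyridine, CH2Cl2, rt, dark
Reagents that add atoms: iodine, II
Why: Johnson α-iodination of an enone (pyridine conjugate addition, iodination of the enolate, elimination); C8a is the only position that can react this way, and iodine with pyridine is too weak an electrophile for the ester-deactivated arene.

Step 10
Reactants: 14 (1R,6R)-6-(TBSO)-3-iodo-1,4-dimethyl-2-oxocyclohex-3-en-1-yl 4-(TBSO)-2-methoxy-6-methylbenzoate; 15 (tributylstannyl)methanol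
Product: 16 (1R,6R)-6-(TBSO)-3-(hydroxymethyl)-1,4-dimethyl-2-oxocyclohex-3-en-1-yl 4-(TBSO)-2-methoxy-6-methylbenzoate
Conditions: Pd(PPh3)4 (10 mol%), CuI (20 mol%), 1,4-dioxane, 90 °C
Reagents that add atoms: none
Why: Migita–Kosugi–Stille coupling of an α-iodoenone with the hydroxymethyl stannane: oxidative addition of zerovalent palladium to the electron-poor vinyl iodide is fast, and the α-oxygenated sp3 group transfers in preference to butyl. C1 enters at the alcohol level, so nothing is reduced beside the C8 ketone.

Step 11
Reactants: 16 (1R,6R)-6-(TBSO)-3-(hydroxymethyl)-1,4-dimethyl-2-oxocyclohex-3-en-1-yl 4-(TBSO)-2-methoxy-6-methylbenzoate; 17 (2E)-but-2-enoyl chloride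
Product: 18 (1R,6R)-3-{[(2E)-but-2-enoyloxy]methyl}-6-(TBSO)-1,4-dimethyl-2-oxocyclohex-3-en-1-yl 4-(TBSO)-2-methoxy-6-methylbenzoate
Conditions: pyridine, CH2Cl2, −20 → 0 °C
Reagents that add atoms: none
Why: O-acylation of the primary allylic alcohol; pyridine is used in place of a trialkylamine so that the acid chloride is not converted into vinylketene, which would give the deconjugated but-3-enoate.

Step 12
Reactants: 18 (1R,6R)-3-{[(2E)-but-2-enoyloxy]methyl}-6-(TBSO)-1,4-dimethyl-2-oxocyclohex-3-en-1-yl 4-(TBSO)-2-methoxy-6-methylbenzoate
Product: 21 (6R,7R)-6-(TBSO)-7-methyl-8-oxo-3-[(1E)-prop-1-en-1-yl]-5,6,7,8-tetrahydro-1H-isochromen-7-yl 4-(TBSO)-2-methoxy-6-methylbenzoate, via hydroxy diketone 19 (not isolated), via cyclic hemiketal 20 (not isolated)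
Conditions: LiN(SiMe3)2 (3 equiv), THF, −78 → −20 °C; AcOH; then TsOH·H2O (10 mol%), CH2Cl2, 4 Å MS, rt
Reagents that add atoms: none
Why: LiN(SiMe3)2 can remove only γ protons of the enone, because C7 is quaternary and the base is too weak for lateral deprotonation of the aroyl 6-methyl group; loss of a proton from the C4a methyl gives the extended enolate, whose terminal carbon C4 adds to the but-2-enoate carbonyl C3 through a six-membered transition state. This closes the pyran ring in a 6-exo-trig mode, with the enolate double bond inside the forming ring and the carbonyl oxygen outside. The tetrahedral lithium hemiketal either persists or expels the O2 alkoxide to give the C4-acylated enone 19, whose doubly activated C4 methylene is deprotonated at once, which pulls the equilibrium forward and is why more than two equivalents of base are used. On acidification O2 adds back to the C3 ketone (hemiketal 20) and water is lost across C3–C4, which should be favourable under catalytic TsOH because the product is a doubly vinylogous ester. The closest known reactions are the Baker–Venkataraman O-to-C acyl transfer with cyclodehydration and the lateral enolate acylation of ortho-methyl aryl carbonyl compounds that leads to isocoumarins and isochromenes. No stereocentre is formed, since C3 of 20 is lost on dehydration, and C6 and C7 are not touched. Site selectivity rests on geometry: C4 lies syn to the C1 tether across the C4a–C8a bond and closes a normal fused ring, whereas the C5 terminus of the ring dienolate lies anti to the tether and could only give a bridged ring with a trans ring double bond, so C5 deprotonation should simply reverse, and conjugate addition of C4 to the but-2-enoate would need an eight-membered ring.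

Step 13
Reactants: 21 (6R,7R)-6-(TBSO)-7-methyl-8-oxo-3-[(1E)-prop-1-en-1-yl]-5,6,7,8-tetrahydro-1H-isochromen-7-yl 4-(TBSO)-2-methoxy-6-methylbenzoate
Product: 22 (6R,7R)-6-hydroxy-7-methyl-8-oxo-3-[(1E)-prop-1-en-1-yl]-5,6,7,8-tetrahydro-1H-isochromen-7-yl 4-hydroxy-2-methoxy-6-methylbenzoate
Conditions: HF·pyridine, pyridine, THF, 0 °C → rt
Reagents that add atoms: none
Why: Buffered acidic fluoride cleaves the aryl and the secondary alkyl silyl ether in one operation; a basic fluoride source is avoided because a C6 alkoxide cis to the C7 ester could take over the aroyl group or open the ring by retro-aldol cleavage. The vinylogous ester, the propenyl group and both stereocentres should not be affected.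

## Compound list

1 | 2,4-dihydroxy-6-methylbenzaldehyde | Cc1cc(O)cc(O)c1C=O | starting material
2 | 4-(TBSO)-2-hydroxy-6-methylbenzaldehyde | Cc1cc(O[Si](C)(C)C(C)(C)C)cc(O)c1C=O | intermediate
3 | 4-(TBSO)-2-methoxy-6-methylbenzaldehyde | COc1cc(O[Si](C)(C)C(C)(C)C)cc(C)c1C=O | intermediate
4 | 4-(TBSO)-2-methoxy-6-methylbenzoic acid | COc1cc(O[Si](C)(C)C(C)(C)C)cc(C)c1C(=O)O | intermediate
5 | 2-methylcyclohexane-1,3-dione | CC1C(=O)CCCC1=O | starting material
6 | phenyliodine bis[4-(TBSO)-2-methoxy-6-methylbenzoate] (trivalent iodine, formed in the flask) | COc1cc(O[Si](C)(C)C(C)(C)C)cc(C)c1C(=O)OI(OC(=O)c1c(C)cc(O[Si](C)(C)C(C)(C)C)cc1OC)c1ccccc1 | intermediate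
7 | 1-methyl-2,6-dioxocyclohexyl 4-(TBSO)-2-methoxy-6-methylbenzoate | CC1(OC(=O)c2c(C)cc(O[Si](C)(C)C(C)(C)C)cc2OC)C(=O)CCCC1=O | intermediate
8 | (1R,2R)-2-hydroxy-1-methyl-6-oxocyclohexyl 4-(TBSO)-2-methoxy-6-methylbenzoate | O=C1[C@](C)(OC(=O)c2c(C)cc(O[Si](C)(C)C(C)(C)C)cc2OC)[C@H](O)CCC1 | intermediate
9 | (1R,2R)-2-(TBSO)-1-methyl-6-oxocyclohexyl 4-(TBSO)-2-methoxy-6-methylbenzoate | O=C1[C@](C)(OC(=O)c2c(C)cc(O[Si](C)(C)C(C)(C)C)cc2OC)[C@H](O[Si](C)(C)C(C)(C)C)CCC1 | intermediate
10 | (1R,6R)-6-(TBSO)-1-methyl-2-[(trimethylsilyl)oxy]cyclohex-2-en-1-yl 4-(TBSO)-2-methoxy-6-methylbenzoate (formed in the flask) | C[Si](C)(C)OC=1[C@](C)(OC(=O)c2c(C)cc(O[Si](C)(C)C(C)(C)C)cc2OC)[C@H](O[Si](C)(C)C(C)(C)C)CCC=1 | intermediate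
11 | (1R,6R)-6-(TBSO)-1-methyl-2-oxocyclohex-3-en-1-yl 4-(TBSO)-2-methoxy-6-methylbenzoate | O=C1[C@](C)(OC(=O)c2c(C)cc(O[Si](C)(C)C(C)(C)C)cc2OC)[C@H](O[Si](C)(C)C(C)(C)C)CC=C1 | intermediate
12 | (1R,6R)-6-(TBSO)-1,4-dimethyl-2-[(trimethylsilyl)oxy]cyclohex-2-en-1-yl 4-(TBSO)-2-methoxy-6-methylbenzoate (C4 epimers, formed in the flask) | C[Si](C)(C)OC=1[C@](C)(OC(=O)c2c(C)cc(O[Si](C)(C)C(C)(C)C)cc2OC)[C@H](O[Si](C)(C)C(C)(C)C)CC(C)C=1 | intermediate
13 | (1R,6R)-6-(TBSO)-1,4-dimethyl-2-oxocyclohex-3-en-1-yl 4-(TBSO)-2-methoxy-6-methylbenzoate | O=C1[C@](C)(OC(=O)c2c(C)cc(O[Si](C)(C)C(C)(C)C)cc2OC)[C@H](O[Si](C)(C)C(C)(C)C)CC(C)=C1 | intermediate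
14 | (1R,6R)-6-(TBSO)-3-iodo-1,4-dimethyl-2-oxocyclohex-3-en-1-yl 4-(TBSO)-2-methoxy-6-methylbenzoate | O=C1[C@](C)(OC(=O)c2c(C)cc(O[Si](C)(C)C(C)(C)C)cc2OC)[C@H](O[Si](C)(C)C(C)(C)C)CC(C)=C1I | intermediate
15 | (tributylstannyl)methanol | OC[Sn](CCCC)(CCCC)CCCC | starting material
16 | (1R,6R)-6-(TBSO)-3-(hydroxymethyl)-1,4-dimethyl-2-oxocyclohex-3-en-1-yl 4-(TBSO)-2-methoxy-6-methylbenzoate | O=C1[C@](C)(OC(=O)c2c(C)cc(O[Si](C)(C)C(C)(C)C)cc2OC)[C@H](O[Si](C)(C)C(C)(C)C)CC(C)=C1CO | intermediate
17 | (2E)-but-2-enoyl chloride | C/C=C/C(Cl)=O | starting material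
18 | (1R,6R)-3-{[(2E)-but-2-enoyloxy]methyl}-6-(TBSO)-1,4-dimethyl-2-oxocyclohex-3-en-1-yl 4-(TBSO)-2-methoxy-6-methylbenzoate | C/C=C/C(=O)OCC1=C(C)C[C@@H](O[Si](C)(C)C(C)(C)C)[C@@](C)(OC(=O)c2c(C)cc(O[Si](C)(C)C(C)(C)C)cc2OC)C1=O | intermediate
19 | (1R,6R)-6-(TBSO)-3-(hydroxymethyl)-1-methyl-2-oxo-4-[(3E)-2-oxopent-3-en-1-yl]cyclohex-3-en-1-yl 4-(TBSO)-2-methoxy-6-methylbenzoate (formed in the flask) | C/C=C/C(=O)CC1=C(CO)C(=O)[C@](C)(OC(=O)c2c(C)cc(O[Si](C)(C)C(C)(C)C)cc2OC)[C@H](O[Si](C)(C)C(C)(C)C)C1 | intermediate
20 | (6R,7R)-6-(TBSO)-3-hydroxy-7-methyl-8-oxo-3-[(1E)-prop-1-en-1-yl]-3,4,5,6,7,8-hexahydro-1H-isochromen-7-yl 4-(TBSO)-2-methoxy-6-methylbenzoate (C3 epimers, formed in the flask) | C/C=C/C1(O)CC2=C(CO1)C(=O)[C@](C)(OC(=O)c3c(C)cc(O[Si](C)(C)C(C)(C)C)cc3OC)[C@H](O[Si](C)(C)C(C)(C)C)C2 | intermediate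
21 | (6R,7R)-6-(TBSO)-7-methyl-8-oxo-3-[(1E)-prop-1-en-1-yl]-5,6,7,8-tetrahydro-1H-isochromen-7-yl 4-(TBSO)-2-methoxy-6-methylbenzoate | C/C=C/C1=CC2=C(CO1)C(=O)[C@](C)(OC(=O)c3c(C)cc(O[Si](C)(C)C(C)(C)C)cc3OC)[C@H](O[Si](C)(C)C(C)(C)C)C2 | intermediate
22 | (6R,7R)-6-hydroxy-7-methyl-8-oxo-3-[(1E)-prop-1-en-1-yl]-5,6,7,8-tetrahydro-1H-isochromen-7-yl 4-hydroxy-2-methoxy-6-methylbenzoate | C/C=C/C1=CC2=C(CO1)C(=O)[C@](C)(OC(=O)c1c(C)cc(O)cc1OC)[C@H](O)C2 | target

## Step count and least certain steps

Total step count: 13. Longest linear sequence: 13 steps (1 → 22); 5, 15 and 17 enter as commercial single inputs.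

Step 12 (key step). What may go wrong:
- Deprotonation of the but-2-enoate γ-methyl in competition with the ring methyl, leading to deconjugation or to an enolate Claisen rearrangement of the allylic ester.
- Deprotonation at C5 followed by vinylogous β-elimination of the O6 silyloxy group. The pseudo-equatorial C6–O bond is poorly aligned for this, but it is not excluded.
- Slow acyl transfer, because a conjugated ester is a weak electrophile.
- Silyl transfer from the aryl ether to the liberated C1 alkoxide.

Fallback: an intermolecular vinylogous aldol route from 16 that returns at 21. Et3SiCl and imidazole give the C1 triethylsilyl ether F1. LiN(SiMe3)2 and Me3SiCl at −78 °C give the silyl dienol ether with an exocyclic methylene on C4a, F2. A vinylogous Mukaiyama aldol addition of F2 to (E)-but-2-enal with BF3·OEt2 at −78 °C joins C4 to C3 and gives the allylic alcohol F3. Dess–Martin periodinane oxidises it to the enone ketone F4. TsOH·H2O in CH2Cl2/MeOH removes the primary triethylsilyl group, after which the C1 hydroxyl closes on C3 and water is lost, giving 21. The acidity of the unsaturated ester is then no longer an issue, at the price of relying on kinetic selection of the methyl protons over C5.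

Step 4. What may go wrong: slow ligand coupling at the fully substituted carbon, so that capture of the iodine-bound enol by traces of water (hydroxylation) competes, and oxidation of the electron-rich aryl ring by trivalent iodine. Fallback: from 4 and 5, returning at 7, with an enolate attack on a peroxide oxygen in place of ligand coupling on iodine. Acid 4 is coupled with H2O2 (urea adduct) and N,N'-dicyclohexylcarbodiimide in CH2Cl2 at 0 °C to the diaroyl peroxide F5, which is used cold and in solution. The sodium enolate of 5 (NaH, THF/DMF, 0 °C) then attacks the O–O bond of F5 through C2 and gives 7 with release of one equivalent of 4.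

Step 5. What may go wrong: poor discrimination between the enantiotopic carbonyls or between the two faces (loss of enantiomeric or diastereomeric purity), over-reduction to the diol, and acyl shift from O7 to O6 during work-up. Fallback: from 7, returning at 8, by asymmetric transfer hydrogenation with RuCl(p-cymene)[(S,S)-TsDPEN] or its enantiomer in HCO2H/Et3N (5:2) at rt. This replaces Lewis-acid-activated borane by outer-sphere hydride transfer in a mildly acidic medium, where acyl migration is suppressed and the second ketone reacts slowly; the ligand enantiomer is chosen to deliver the 6R carbinol. It makes no compound outside the list.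

Step 10. What may go wrong: slow transmetalation of the sp3 stannane at the hindered tetrasubstituted vinylpalladium, so that protodeiodination or butyl transfer takes over. Fallback: from 14, returning at 16, by reductive carbonylation and chemoselective reduction. Pd(PPh3)4, CO (1 atm) and slowly added Bu3SnH in THF at 50 °C give the aldehyde F6. NaBH(OAc)3 in THF with a little AcOH then reduces the aldehyde and leaves the hindered, conjugated C8 ketone; conjugate reduction is disfavoured because C4a is fully substituted.

## Further compounds

F1 | step 12 | (1R,6R)-6-(TBSO)-1,4-dimethyl-2-oxo-3-{[(triethylsilyl)oxy]methyl}cyclohex-3-en-1-yl 4-(TBSO)-2-methoxy-6-methylbenzoate | O=C1[C@](C)(OC(=O)c2c(C)cc(O[Si](C)(C)C(C)(C)C)cc2OC)[C@H](O[Si](C)(C)C(C)(C)C)CC(C)=C1CO[Si](CC)(CC)CC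
F2 | step 12 | (1R,6R)-6-(TBSO)-1-methyl-4-methylidene-3-{[(triethylsilyl)oxy]methyl}-2-[(trimethylsilyl)oxy]cyclohex-2-en-1-yl 4-(TBSO)-2-methoxy-6-methylbenzoate | C[Si](C)(C)OC=1[C@](C)(OC(=O)c2c(C)cc(O[Si](C)(C)C(C)(C)C)cc2OC)[C@H](O[Si](C)(C)C(C)(C)C)CC(=C)C=1CO[Si](CC)(CC)CC
F3 | step 12 | (1R,6R)-6-(TBSO)-4-[(3E)-2-hydroxypent-3-en-1-yl]-1-methyl-2-oxo-3-{[(triethylsilyl)oxy]methyl}cyclohex-3-en-1-yl 4-(TBSO)-2-methoxy-6-methylbenzoate (carbinol epimers) | O=C1[C@](C)(OC(=O)c2c(C)cc(O[Si](C)(C)C(C)(C)C)cc2OC)[C@H](O[Si](C)(C)C(C)(C)C)CC(CC(O)/C=C/C)=C1CO[Si](CC)(CC)CC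
F4 | step 12 | (1R,6R)-6-(TBSO)-1-methyl-2-oxo-4-[(3E)-2-oxopent-3-en-1-yl]-3-{[(triethylsilyl)oxy]methyl}cyclohex-3-en-1-yl 4-(TBSO)-2-methoxy-6-methylbenzoate | O=C1[C@](C)(OC(=O)c2c(C)cc(O[Si](C)(C)C(C)(C)C)cc2OC)[C@H](O[Si](C)(C)C(C)(C)C)CC(CC(=O)/C=C/C)=C1CO[Si](CC)(CC)CC
F5 | step 4 | bis[4-(TBSO)-2-methoxy-6-methylbenzoyl] peroxide | COc1cc(O[Si](C)(C)C(C)(C)C)cc(C)c1C(=O)OOC(=O)c1c(C)cc(O[Si](C)(C)C(C)(C)C)cc1OC
F0 | step 5 | none | none
F6 | step 10 | (1R,6R)-6-(TBSO)-3-formyl-1,4-dimethyl-2-oxocyclohex-3-en-1-yl 4-(TBSO)-2-methoxy-6-methylbenzoate | O=C1[C@](C)(OC(=O)c2c(C)cc(O[Si](C)(C)C(C)(C)C)cc2OC)[C@H](O[Si](C)(C)C(C)(C)C)CC(C)=C1C=O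
A1 | alternative 1 | methyl (4R,5R)-4-{[4-(TBSO)-2-methoxy-6-methylbenzoyl]oxy}-5-(TBSO)-4-methyl-3,9-dioxoundec-10-en-7-ynoate, (10E) | COC(=O)CC(=O)[C@](C)(OC(=O)c1c(C)cc(O[Si](C)(C)C(C)(C)C)cc1OC)[C@H](O[Si](C)(C)C(C)(C)C)CC#CC(=O)/C=C/C
A2 | alternative 1 | (6R,7R)-6-(TBSO)-7-methyl-1,8-dioxo-3-[(1E)-prop-1-en-1-yl]-5,6,7,8-tetrahydro-1H-isochromen-7-yl 4-(TBSO)-2-methoxy-6-methylbenzoate | C/C=C/C1=CC2=C(C(=O)O1)C(=O)[C@](C)(OC(=O)c3c(C)cc(O[Si](C)(C)C(C)(C)C)cc3OC)[C@H](O[Si](C)(C)C(C)(C)C)C2
A3 | alternative 2 | 4-[(2R)-2-(TBSO)-3-oxobutyl]-6-[(1E)-prop-1-en-1-yl]-2H-pyran-3-carbaldehyde | C/C=C/C1=CC(C[C@@H](O[Si](C)(C)C(C)(C)C)C(C)=O)=C(C=O)CO1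
A4 | alternative 2 | (6R,7R)-6-(TBSO)-7-hydroxy-7-methyl-3-[(1E)-prop-1-en-1-yl]-6,7-dihydro-1H-isochromen-8(5H)-one | C/C=C/C1=CC2=C(CO1)C(=O)[C@](C)(O)[C@H](O[Si](C)(C)C(C)(C)C)C2
A5 | alternative 3 | methyl (2R)-2-{[4-(TBSO)-2-methoxy-6-methylbenzoyl]oxy}-2-methyl-3-oxopropanoate | COC(=O)[C@](C)(OC(=O)c1c(C)cc(O[Si](C)(C)C(C)(C)C)cc1OC)C=O
A6 | alternative 3 | methyl acetoacetate (methyl 3-oxobutanoate) | COC(=O)CC(C)=O
A7 | alternative 3 | methyl (4R,5R)-5-{[4-(TBSO)-2-methoxy-6-methylbenzoyl]oxy}-2,4-dihydroxy-5-methyl-6-oxocyclohex-1-ene-1-carboxylate | COC(=O)C1=C(O)C[C@@H](O)[C@@](C)(OC(=O)c2c(C)cc(O[Si](C)(C)C(C)(C)C)cc2OC)C1=O
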